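The flavonol is cut through ring A: the C4a–C5 and C8–C8a bonds are broken, so that C5–C8 with their oxygens on C5 and C7 become an acetoacetate-derived 1,3-dioxygenated diene and the C4a=C8a bond becomes the C5=C6 enone alkene of a monocyclic 4-pyranone that already carries ring B at C2 and the protected 3-oxygen (ring C). One Diels–Alder/elimination cascade then forges both bonds and aromatises ring A, a phenylsulfinyl group on the pyranone serving as activator and as leaving group. The dienophile is 2-(4-methoxyphenyl)-5-(phenylsulfinyl)-3-(SEM-oxy)-4-pyranone, made by bromination, Suzuki coupling and sulfenylation of 3-hydroxy-4-pyranone.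

Key step: step 8

Remark: sulfur in 7 is a stereocenter that is formed and used as the racemate, and the 3-oxygen is carried as its 2-(trimethylsilyl)ethoxymethyl (SEM) acetal so that the last unmasking can be done with fluoride beside the acid-labile prenyl aryl ether.

Step 1
Reactants: 1 3-hydroxy-4H-pyran-4-one
Product: 2 2-bromo-3-hydroxy-4H-pyran-4-one
Conditions: NBS (1.05 equiv), MeCN, 0 °C to rt
Reagents that add atoms: N-bromosuccinimide, O=C1CCC(=O)N1Br
Why: Electrophilic bromination of the enol, in which the free 3-OH activates the adjacent C2, the site at which 3-hydroxy-4-pyranones of the kojic acid family are halogenated, so one equivalent of NBS should give the 2-bromide.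

Step 2
Reactants: 2 2-bromo-3-hydroxy-4H-pyran-4-one
Product: 3 2-bromo-3-{[2-(trimethylsilyl)ethoxy]methoxy}-4H-pyran-4-one
Conditions: SEMCl, iPr2NEt, CH2Cl2, 0 °C to rt
Reagents that add atoms: 2-(trimethylsilyl)ethoxymethyl chloride, C[Si](C)(C)CCOCCl
Why: Williamson-type O-alkylation of the acidic enol gives a formaldehyde acetal that should withstand base, palladium catalysis, peracid and brief dilute acid and can later be removed with fluoride.

Step 3
Reactants: 3 2-bromo-3-{[2-(trimethylsilyl)ethoxy]methoxy}-4H-pyran-4-one; 4 (4-methoxyphenyl)boronic acid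
Product: 5 2-(4-methoxyphenyl)-3-{[2-(trimethylsilyl)ethoxy]methoxy}-4H-pyran-4-one
Conditions: Pd(PPh3)4 (5 mol %), K2CO3, 1,4-dioxane/H2O, 80 °C
Reagents that add atoms: none
Why: Suzuki–Miyaura coupling, in which the C2–Br bond of the β-bromo enone (a vinylogous acyl bromide) should add readily to zerovalent palladium and the boronic acid delivers ring B.

Step 4
Reactants: 5 2-(4-methoxyphenyl)-3-{[2-(trimethylsilyl)ethoxy]methoxy}-4H-pyran-4-one
Product: 6 2-(4-methoxyphenyl)-5-(phenylthio)-3-{[2-(trimethylsilyl)ethoxy]methoxy}-4H-pyran-4-one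
Conditions: PhSH, NCS, CH2Cl2, 0 °C; then 5, pyridine, 0 °C to rt
Reagents that add atoms: benzenesulfenyl chloride, ClSc1ccccc1 (made in the flask from thiophenol, Sc1ccccc1, and N-chlorosuccinimide)
Why: Electrophilic α-sulfenylation of the vinylogous ester, as in the C3-sulfenylation of chromones and flavones: C5 is the only unsubstituted enol-ether β-carbon (C3 is blocked), so sulfenyl transfer there and loss of the C5 proton to pyridine should give the 5-phenylthio pyranone.

Step 5
Reactants: 6 2-(4-methoxyphenyl)-5-(phenylthio)-3-{[2-(trimethylsilyl)ethoxy]methoxy}-4H-pyran-4-one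
Product: 7 2-(4-methoxyphenyl)-5-(phenylsulfinyl)-3-{[2-(trimethylsilyl)ethoxy]methoxy}-4H-pyran-4-one (racemic at sulfur)
Conditions: mCPBA (1.0 equiv), CH2Cl2, −40 °C to 0 °C
Reagents that add atoms: 3-chloroperoxybenzoic acid, O=C(OO)c1cccc(Cl)c1
Why: Chemoselective sulfide-to-sulfoxide oxidation with one equivalent of peracid at low temperature; the new sulfur stereocenter is not controlled because it is lost in step 8.

Step 6
Reactants: 8 methyl acetoacetate
Product: 9 methyl 3-[(trimethylsilyl)oxy]but-2-enoate (E/Z mixture)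
Conditions: TMSCl, Et3N, hexane, rt
Reagents that add atoms: chlorotrimethylsilane, C[Si](C)(C)Cl
Why: Silyl enol ether formation by O-silylation of the β-keto ester enol under soft-enolisation conditions.

Step 7
Reactants: 9 methyl 3-[(trimethylsilyl)oxy]but-2-enoate
Product: 10 (Z)-1-methoxy-1,3-bis[(trimethylsilyl)oxy]buta-1,3-diene (Chan's diene)
Conditions: LiN(iPr)2, THF, −78 °C; TMSCl, −78 °C to rt
Reagents that add atoms: chlorotrimethylsilane, C[Si](C)(C)Cl
Why: Silyl ketene acetal formation by γ-deprotonation of the silyl enol ether and O-silylation of the dienolate; the double-bond geometry of the diene is of no consequence, since it disappears on aromatisation.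

Step 8
Reactants: 7 2-(4-methoxyphenyl)-5-(phenylsulfinyl)-3-{[2-(trimethylsilyl)ethoxy]methoxy}-4H-pyran-4-one; 10 (Z)-1-methoxy-1,3-bis[(trimethylsilyl)oxy]buta-1,3-diene
Product: 13 5,7-dihydroxy-2-(4-methoxyphenyl)-3-{[2-(trimethylsilyl)ethoxy]methoxy}-4H-chromen-4-one, via cis-fused sulfinyl cycloadduct 11 (not isolated), via 5,8-dihydrochromenone mixed ketal 12 (not isolated)
Conditions: 10 (3 equiv), toluene, rt to 80 °C; then 1 M HCl, THF, 0 °C
Reagents that add atoms: none
Why: Proposed new method: the electron-rich diene 10 should add across the sulfinyl-activated C5=C6 bond of 7 in an asynchronous [4+2] sense (in the limit a Mukaiyama–Michael addition of the diene CH2 terminus to C6, then closure of the α-sulfinyl enol carbon C5 onto the ketene-acetal carbon), giving cis-fused 11 with the sulfinyl group and the C8a hydrogen syn. Thermal syn-elimination of benzenesulfenic acid from 11 should restore the C4a=C8a bond (12), and dilute acid then removes the silyl groups, expels methanol from C5 and lets the dienone tautomerise to the resorcinol ring A. The closest known reaction type is the Diels–Alder/elimination/aromatisation of 3-sulfinylchromones and of halo- or sulfinylquinones with Chan's or Brassard's diene, whereas a monocyclic 5-sulfinyl-4-pyranone has not been used as the dienophile. Ring A is closed by the cycloaddition itself, suprafacial on both partners (in the stepwise limit a 6-(enolexo)-exo-trig closure), which forms C4a–C5 and C8–C8a in flavone numbering. No stereocenter has to be controlled, since C4a, C5, C8a and sulfur all become planar or are lost. The step needs regioselectivity, secured by matching the nucleophilic CH2 terminus with the doubly activated β-carbon C6 so that oxygen ends up on C5 and C7, and site selectivity for C5=C6 over C2=C3, secured by the sulfinyl group and by the aryl-blocked, tetrasubstituted C2=C3 bond.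

Step 9
Reactants: 13 5,7-dihydroxy-2-(4-methoxyphenyl)-3-{[2-(trimethylsilyl)ethoxy]methoxy}-4H-chromen-4-one; 14 prenyl bromide (1-bromo-3-methylbut-2-ene)
Product: 15 5-hydroxy-2-(4-methoxyphenyl)-7-[(3-methylbut-2-en-1-yl)oxy]-3-{[2-(trimethylsilyl)ethoxy]methoxy}-4H-chromen-4-one
Conditions: K2CO3 (1.2 equiv), acetone, 50 °C
Reagents that add atoms: none
Why: Williamson etherification (SN2 at the primary allylic carbon): the 7-OH is the most acidic phenol, the 5-OH is tied up in a hydrogen bond to the C4 carbonyl and the 3-oxygen is capped, so one equivalent of prenyl bromide should alkylate O-7 only.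

Step 10
Reactants: 15 5-hydroxy-2-(4-methoxyphenyl)-7-[(3-methylbut-2-en-1-yl)oxy]-3-{[2-(trimethylsilyl)ethoxy]methoxy}-4H-chromen-4-one
Product: 16 3,5-dihydroxy-2-(4-methoxyphenyl)-7-[(3-methylbut-2-en-1-yl)oxy]-4H-chromen-4-one
Conditions: Bu4NF (5 equiv), THF, 50 °C, argon; then dilute aq. HCl to pH 5, 0 °C
Reagents that add atoms: none
Why: Fluoride-induced fragmentation of the SEM acetal (attack at silicon, loss of ethene and formaldehyde) should free the 3-OH under conditions to which the prenyl aryl ether and the free 5-OH are inert.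

Compound list
1 | 3-hydroxy-4H-pyran-4-one (pyromeconic acid) | O=c1ccocc1O | starting material
2 | 2-bromo-3-hydroxy-4H-pyran-4-one | O=c1ccoc(Br)c1O | intermediate
3 | 2-bromo-3-{[2-(trimethylsilyl)ethoxy]methoxy}-4H-pyran-4-one | C[Si](C)(C)CCOCOc1c(Br)occc1=O | intermediate
4 | (4-methoxyphenyl)boronic acid | COc1ccc(cc1)B(O)O | starting material
5 | 2-(4-methoxyphenyl)-3-{[2-(trimethylsilyl)ethoxy]methoxy}-4H-pyran-4-one | COc1ccc(cc1)-c1occc(=O)c1OCOCC[Si](C)(C)C | intermediate
6 | 2-(4-methoxyphenyl)-5-(phenylthio)-3-{[2-(trimethylsilyl)ethoxy]methoxy}-4H-pyran-4-one | COc1ccc(cc1)-c1occ(Sc2ccccc2)c(=O)c1OCOCC[Si](C)(C)C | intermediate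
7 | 2-(4-methoxyphenyl)-5-(phenylsulfinyl)-3-{[2-(trimethylsilyl)ethoxy]methoxy}-4H-pyran-4-one (racemic at sulfur) | COc1ccc(cc1)-c1occ(S(=O)c2ccccc2)c(=O)c1OCOCC[Si](C)(C)C | intermediate
8 | methyl acetoacetate | COC(=O)CC(C)=O | starting material
9 | methyl 3-[(trimethylsilyl)oxy]but-2-enoate (E/Z mixture) | COC(=O)C=C(C)O[Si](C)(C)C | intermediate
10 | (Z)-1-methoxy-1,3-bis[(trimethylsilyl)oxy]buta-1,3-diene (Chan's diene) | CO/C(O[Si](C)(C)C)=C/C(=C)O[Si](C)(C)C | intermediate
11 | 5-methoxy-2-(4-methoxyphenyl)-4a-(phenylsulfinyl)-3-{[2-(trimethylsilyl)ethoxy]methoxy}-5,7-bis[(trimethylsilyl)oxy]-4a,5,8,8a-tetrahydro-4H-chromen-4-one (racemic; cis ring fusion shown as relative configuration; sulfur and C5 unassigned) | COc1ccc(cc1)C1=C(OCOCC[Si](C)(C)C)C(=O)[C@]2(S(=O)c3ccccc3)[C@H](O1)CC(O[Si](C)(C)C)=CC2(OC)O[Si](C)(C)C | intermediate (not isolated)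
12 | 5-methoxy-2-(4-methoxyphenyl)-3-{[2-(trimethylsilyl)ethoxy]methoxy}-5,7-bis[(trimethylsilyl)oxy]-5,8-dihydro-4H-chromen-4-one (racemic at C5) | COc1ccc(cc1)C1=C(OCOCC[Si](C)(C)C)C(=O)C2=C(O1)CC(O[Si](C)(C)C)=CC2(OC)O[Si](C)(C)C | intermediate (not isolated)
13 | 5,7-dihydroxy-2-(4-methoxyphenyl)-3-{[2-(trimethylsilyl)ethoxy]methoxy}-4H-chromen-4-one | COc1ccc(cc1)-c1oc2cc(O)cc(O)c2c(=O)c1OCOCC[Si](C)(C)C | intermediate
14 | prenyl bromide (1-bromo-3-methylbut-2-ene) | CC(C)=CCBr | starting material
15 | 5-hydroxy-2-(4-methoxyphenyl)-7-[(3-methylbut-2-en-1-yl)oxy]-3-{[2-(trimethylsilyl)ethoxy]methoxy}-4H-chromen-4-one | COc1ccc(cc1)-c1oc2cc(OCC=C(C)C)cc(O)c2c(=O)c1OCOCC[Si](C)(C)C | intermediate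
16 | 3,5-dihydroxy-2-(4-methoxyphenyl)-7-[(3-methylbut-2-en-1-yl)oxy]-4H-chromen-4-one | COc1ccc(-c2oc3cc(OCC=C(C)C)cc(O)c3c(=O)c2O)cc1 | target

Total step count: 10. Longest linear sequence: 8 steps (steps 1–5 and 8–10); the diene branch (steps 6 and 7) is two steps.

Steps most likely to fail

Step 8 (the labelled step). After conjugate addition at C6 the pyranone ring may open by loss of the ring oxygen instead of closing ring A. The silyl ketene acetal may also consume the sulfoxide in a Pummerer-type reaction, and the liberated sulfenic acid may sulfenylate the electron-rich new ring. The fallback uses known flavone chemistry and no pyranone. It sets out from prenyl bromide 14 and comes back to the route at target 16. Commercial acacetin (5,7-dihydroxy-4'-methoxyflavone) would be alkylated at the 7-OH with 14 (K2CO3, acetone) to give 5-hydroxy-2-(4-methoxyphenyl)-7-[(3-methylbut-2-en-1-yl)oxy]-4H-chromen-4-one F1. The chelated 5-OH would then be capped (NaH, SEMCl, DMF) to give 2-(4-methoxyphenyl)-7-[(3-methylbut-2-en-1-yl)oxy]-5-{[2-(trimethylsilyl)ethoxy]methoxy}-4H-chromen-4-one F2. C3 would be lithiated with LiN(iPr)2 at −78 °C, borylated with B(OMe)3 and oxidised with H2O2/NaOH, conditions that leave the prenyl alkene alone, to give 3-hydroxy-2-(4-methoxyphenyl)-7-[(3-methylbut-2-en-1-yl)oxy]-5-{[2-(trimethylsilyl)ethoxy]methoxy}-4H-chromen-4-one F3. Bu4NF in THF would finally free the 5-OH and give 16.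

Step 4. Sulfenyl transfer to C5 of the weakly nucleophilic pyranone may be slow, and reversible attack on the more electron-rich C2=C3 bond may lead to decomposition. The fallback replaces electrophilic sulfenylation by halogenation and cross-coupling. It sets out from 3 and comes back at 6. Bromine would be added across C5=C6 of 3 and HBr removed with Et3N (CH2Cl2, 0 °C) to give 2,5-dibromo-3-{[2-(trimethylsilyl)ethoxy]methoxy}-4H-pyran-4-one F4, with no anisyl ring yet present to compete. Site-selective Suzuki–Miyaura coupling with 4 at the more electrophilic β-carbon C2 (Pd(PPh3)4, K2CO3, dioxane/H2O, 60 °C) would give 5-bromo-2-(4-methoxyphenyl)-3-{[2-(trimethylsilyl)ethoxy]methoxy}-4H-pyran-4-one F5. C–S coupling of F5 with thiophenol (Pd2(dba)3, Xantphos, iPr2NEt, dioxane, 90 °C) would then give 6.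

Step 10. Fragmentation of the SEM acetal may be sluggish, and the formaldehyde released may hydroxymethylate the electron-rich ring A under the basic conditions. The fallback removes the acetal before the prenyl group is present and differentiates the hydroxyls by acylation. It sets out from 13 and comes back at 16. HCl in MeOH (50 °C) would cleave the SEM group of 13 to give kaempferide, 3,5,7-trihydroxy-2-(4-methoxyphenyl)-4H-chromen-4-one F6. Ac2O/pyridine would give the triacetate, 2-(4-methoxyphenyl)-4-oxo-4H-chromene-3,5,7-triyl triacetate F7. Thiophenol and imidazole in N-methylpyrrolidone would remove the most labile 7-O-acetyl group selectively to give 7-hydroxy-2-(4-methoxyphenyl)-4-oxo-4H-chromene-3,5-diyl diacetate F8. Mitsunobu etherification with 3-methylbut-2-en-1-ol (PPh3, diisopropyl azodicarboxylate, THF), which is neutral and avoids acyl migration, would give 2-(4-methoxyphenyl)-7-[(3-methylbut-2-en-1-yl)oxy]-4-oxo-4H-chromene-3,5-diyl diacetate F9. K2CO3 in MeOH at rt would then remove both acetates and give 16.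

Further compounds
F1 | step 8 | 5-hydroxy-2-(4-methoxyphenyl)-7-[(3-methylbut-2-en-1-yl)oxy]-4H-chromen-4-one | COc1ccc(cc1)-c1cc(=O)c2c(O)cc(OCC=C(C)C)cc2o1
F2 | step 8 | 2-(4-methoxyphenyl)-7-[(3-methylbut-2-en-1-yl)oxy]-5-{[2-(trimethylsilyl)ethoxy]methoxy}-4H-chromen-4-one | COc1ccc(cc1)-c1cc(=O)c2c(OCOCC[Si](C)(C)C)cc(OCC=C(C)C)cc2o1
F3 | step 8 | 3-hydroxy-2-(4-methoxyphenyl)-7-[(3-methylbut-2-en-1-yl)oxy]-5-{[2-(trimethylsilyl)ethoxy]methoxy}-4H-chromen-4-one | COc1ccc(cc1)-c1oc2cc(OCC=C(C)C)cc(OCOCC[Si](C)(C)C)c2c(=O)c1O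
F4 | step 4 | 2,5-dibromo-3-{[2-(trimethylsilyl)ethoxy]methoxy}-4H-pyran-4-one | C[Si](C)(C)CCOCOc1c(Br)occ(Br)c1=O
F5 | step 4 | 5-bromo-2-(4-methoxyphenyl)-3-{[2-(trimethylsilyl)ethoxy]methoxy}-4H-pyran-4-one | COc1ccc(cc1)-c1occ(Br)c(=O)c1OCOCC[Si](C)(C)C
F6 | step 10 | 3,5,7-trihydroxy-2-(4-methoxyphenyl)-4H-chromen-4-one (kaempferide) | COc1ccc(cc1)-c1oc2cc(O)cc(O)c2c(=O)c1O
F7 | step 10 | 2-(4-methoxyphenyl)-4-oxo-4H-chromene-3,5,7-triyl triacetate | COc1ccc(cc1)-c1oc2cc(OC(C)=O)cc(OC(C)=O)c2c(=O)c1OC(C)=O
F8 | step 10 | 7-hydroxy-2-(4-methoxyphenyl)-4-oxo-4H-chromene-3,5-diyl diacetate | COc1ccc(cc1)-c1oc2cc(O)cc(OC(C)=O)c2c(=O)c1OC(C)=O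
F9 | step 10 | 2-(4-methoxyphenyl)-7-[(3-methylbut-2-en-1-yl)oxy]-4-oxo-4H-chromene-3,5-diyl diacetate | COc1ccc(cc1)-c1oc2cc(OCC=C(C)C)cc(OC(C)=O)c2c(=O)c1OC(C)=O
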